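**Plan**
- Retrosynthesis: cut the C1–O ester bond (vanilloyl unit) and the C6–C7 epoxide, then open the C4–C10 bond and return C4 to C9 (reverse 1,2-shift). This gives a cis-fused 6-6 octalin with C9–OH, C10–OMs and C1–OH, which is cut at C9=C10 (olefination), C1–isopropyl (Grignard addition) and C4–allyl (allylation of a Birch-derived enol ether of 2,5-dimethylphenol).
- Enabling feature (numbering: C1 ester carbon, C2/C3 CH2, C4 quaternary C–CH3, C5 CH2, C6/C7 epoxide carbons, C8 CH2, C9 carbinol, C10 ring-fusion CH; ring A = cyclopentane, ring B = cycloheptane): C9, C10 and C1 form an aldol-type 1,3-dioxygen triad and C10 also carries quaternary C4, so a pinacol-type shift of C4 from C9 to C10 turns a decalin into rings A and B.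
- Forward ring order: the cyclohexene ring (future ring B) comes from the Birch reduction; the second six-membered ring from an intramolecular Horner–Wadsworth–Emmons olefination; ring A (contraction) and ring B (expansion) arise together in the 1,2-shift; ester and epoxide come last.
- Stereochemistry: C4 from enantioselective Tsuji allylation with (S)-t-Bu-PHOX; C1 from Grignard attack anti to the C4 methyl; the C9/C10 oxygens from C1–OH-directed osmylation; C10 by inversion and C4 by retention in the shift; the C9 carbinol from C1–OH-delivered hydride; C6/C7 from C9–OH-directed epoxidation.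

Key step: step 10

Remark 1: target numbering is used for all intermediates; β is the face of the C4 methyl group, α the opposite face.
Remark 2: a C1–C10 epoxide was weighed as the leaving group at C10 and set aside, because an epoxide C–O bond on a six-membered ring lies antiperiplanar to an exocyclic substituent of C9 and never to the C9–C4 ring bond. The equatorial mesylate of the cis-fused 9,10-diol has the required alignment; the shift, the ring contraction and the ring expansion are the same.
Remark 3: 4-(benzyloxy)-3-methoxybenzoic acid (O-benzylvanillic acid), diallyl carbonate, dimethyl (diazomethyl)phosphonate and isopropylmagnesium chloride are taken as purchased.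
Remark 4: the enantiomeric purity set in step 3 can be raised by recrystallisation of a later crystalline intermediate (for example triol 13) if needed.

**Route**

Step 1
Reactants: 1 2,5-dimethylphenol
Product: 2 tert-butyl(2,5-dimethylphenoxy)dimethylsilane
Conditions: TBSCl, imidazole, DMF, 25 °C
Reagents that add atoms: tert-butyldimethylsilyl chloride, CC(C)(C)[Si](C)(C)Cl
Why: Silyl ether formation on the phenol gives an aryl ether that survives dissolving-metal reduction and later serves as a regiodefined silyl enol ether.

Step 2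
Reactants: 2 tert-butyl(2,5-dimethylphenoxy)dimethylsilane
Product: 3 tert-butyl[(2,5-dimethylcyclohexa-1,4-dien-1-yl)oxy]dimethylsilane
Conditions: Li, NH3 (l), THF, t-BuOH, −78 °C
Reagents that add atoms: none
Why: Birch reduction of the aryl silyl ether leaves the oxygen- and methyl-bearing carbons on the two remaining double bonds, so one 1,4-diene forms whose enol ether double bond ends at the carbon that becomes C4.

Step 3
Reactants: 3 tert-butyl[(2,5-dimethylcyclohexa-1,4-dien-1-yl)oxy]dimethylsilane; 4 diallyl carbonate
Product: 5 (R)-2-allyl-2,5-dimethylcyclohex-4-en-1-one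
Conditions: Pd2(dba)3 (2.5 mol %), (S)-t-Bu-PHOX (6.25 mol %), Bu4N[Ph3SiF2] (35 mol %), THF, 25 °C
Reagents that add atoms: diallyl carbonate (4), C=CCOC(=O)OCC=C
Why: Enantioselective Tsuji allylation of a silyl enol ether sets quaternary C4 when the fluoride-released enolate attacks the allylpalladium–PHOX complex; the (S)-ligand is chosen because it gives the spatial arrangement of (S)-2-allyl-2-methylcyclohexanone, which carries the label R here.

Step 4
Reactants: 5 (R)-2-allyl-2,5-dimethylcyclohex-4-en-1-one
Product: 6 3-[(1R)-1,4-dimethyl-2-oxocyclohex-4-en-1-yl]propanal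
Conditions: PdCl2(PhCN)2 (10 mol %), CuCl2·2H2O (10 mol %), AgNO2 (5 mol %), O2 (1 atm), t-BuOH/MeNO2 15:1, 25 °C
Reagents that add atoms: dioxygen, O=O
Why: Aldehyde-selective (anti-Markovnikov) nitrite-modified Wacker oxidation, a reaction suited to allyl groups on quaternary carbons, oxidises only the terminal alkene and leaves the trisubstituted ring alkene.

Step 5
Reactants: 6 3-[(1R)-1,4-dimethyl-2-oxocyclohex-4-en-1-yl]propanal; 7 dimethyl (diazomethyl)phosphonate
Product: 8 dimethyl {4-[(1R)-1,4-dimethyl-2-oxocyclohex-4-en-1-yl]-2-oxobutyl}phosphonate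
Conditions: SnCl2 (10 mol %), CH2Cl2, 25 °C
Reagents that add atoms: dimethyl (diazomethyl)phosphonate (7), COP(=O)(OC)C=[N+]=[N-]
Why: Roskamp reaction: Lewis-acid-catalysed addition of the diazo compound to the aldehyde and 1,2-hydride shift with loss of N2 give the β-keto phosphonate (C1 carbonyl, C10 methylene), while the hindered ring ketone does not react.

Step 6
Reactants: 8 dimethyl {4-[(1R)-1,4-dimethyl-2-oxocyclohex-4-en-1-yl]-2-oxobutyl}phosphonate
Product: 9 (4aR)-4a,7-dimethyl-4,4a,5,8-tetrahydronaphthalen-2(3H)-one
Conditions: NaH (1.0 equiv), THF, 0 to 50 °C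
Reagents that add atoms: none
Why: Intramolecular Horner–Wadsworth–Emmons olefination closes the second six-membered ring as the C1 enone with the C9=C10 bond; one equivalent of base removes only the acidic phosphonate proton, so the skipped C6=C7 alkene should not move into conjugation.

Step 7
Reactants: 9 (4aR)-4a,7-dimethyl-4,4a,5,8-tetrahydronaphthalen-2(3H)-one; 10 isopropylmagnesium chloride
Product: 11 (2R,4aR)-4a,7-dimethyl-2-(propan-2-yl)-2,3,4,4a,5,8-hexahydronaphthalen-2-ol
Conditions: i-PrMgCl (1.5 equiv), LaCl3·2LiCl (1.0 equiv), THF, −20 °C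
Reagents that add atoms: isopropylmagnesium chloride (10), CC(C)[Mg]Cl
Why: Lanthanide-promoted 1,2-Grignard addition to the enone avoids enolisation, reduction and conjugate addition; axial attack on the face opposite the angular C4 methyl should place the new C1 hydroxyl β and the isopropyl group α.

Step 8
Reactants: 11 (2R,4aR)-4a,7-dimethyl-2-(propan-2-yl)-2,3,4,4a,5,8-hexahydronaphthalen-2-ol
Product: 13 cis-fused 1β,9β,10β-triol, via osmate ester TMEDA complex 12 (not isolated)
Conditions: OsO4 (1.05 equiv), TMEDA (1.1 equiv), CH2Cl2, −78 °C; then Na2SO3, H2O/THF, reflux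
Reagents that add atoms: osmium tetroxide, O=[Os](=O)(=O)=O
Why: Hydrogen-bond-directed dihydroxylation with OsO4·TMEDA: the C1 hydroxyl binds the oxidant and delivers it to the allylic C9=C10 alkene on its own face, so both new hydroxyls are β (cis ring fusion), while the C6=C7 alkene has no hydroxyl within reach and should survive one equivalent at −78 °C.

Step 9
Reactants: 13 cis-fused 1β,9β,10β-triol
Product: 14 C10 methanesulfonate of triol 13
Conditions: MsCl (1.2 equiv), Et3N, CH2Cl2, −20 °C
Reagents that add atoms: methanesulfonyl chloride, CS(=O)(=O)Cl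
Why: Sulfonylation through sulfene picks the only secondary hydroxyl (C10) in the presence of the two tertiary ones; the crude mesylate is used without chromatography.

Step 10
Reactants: 14 C10 methanesulfonate of triol 13
Product: 16 trans-fused hydroxy ketone (C9 ketone; C1β-OH; H-10 α), via bis(diethylaluminium) dialkoxide 15 (not isolated)
Conditions: Et3Al (3 equiv), CH2Cl2, −78 to 0 °C; work-up with aqueous KNaC4H4O6
Reagents that add atoms: none
Why: Et3Al converts both tertiary hydroxyls into aluminium alkoxides (15) and activates the mesylate; the C9 alkoxide then closes down to the carbonyl while the C9–C4 bond shifts to C10 from the side opposite the leaving C10–O bond, a stereospecific pinacol-type (semipinacol) 1,2-shift of the kind known for β-mesyloxy alcohols with organoaluminium reagents and for decalin-diol monosulfonates that give hydroazulenones. Ring A closes by contraction of the mesylate-bearing cyclohexane (C4 moves from C9 to C10, six to five) and ring B by the matching one-carbon expansion of the cyclohexene ring (C10 is inserted between C9 and C4, six to seven). C10 is the only stereocentre made: it is inverted, C4 migrates with retention, and because the mesylate, the C1 oxygen and the C4 methyl all sit on the β face the product has H-10 trans to the C4 methyl and the C1 hydroxyl cis to C9. The selectivity needed is C4 over C8 and over C2: the cis ring fusion allows the chair in which isopropyl and mesylate are equatorial (the other chair has isopropyl and C8 syn-diaxial), and there C9–C4 is antiperiplanar to C10–OMs while C9–C8 is gauche. The C1–C2 bond is also antiperiplanar, but C2 is a primary carbon and C4 a fully substituted one, so the far higher migratory aptitude of the tertiary centre should decide; elimination cannot compete because C9 and C1 carry no hydrogen.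

Step 11
Reactants: 16 trans-fused hydroxy ketone
Product: 17 1β,9α-diol
Conditions: Me4NBH(OAc)3 (5 equiv), MeCN/AcOH 1:1, −30 °C
Reagents that add atoms: none
Why: Hydroxyl-directed reduction (Evans–Saksena reduction): the C1 hydroxyl exchanges onto boron and delivers hydride to the C9 carbonyl through a six-membered chair transition state from the side of the C1 oxygen, which should give the 9α-alcohol of the target.

Step 12
Reactants: 17 1β,9α-diol
Product: 18 C9 tert-butyldimethylsilyl ether of diol 17
Conditions: TBSOTf (1.1 equiv), 2,6-lutidine, CH2Cl2, −78 °C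
Reagents that add atoms: tert-butyldimethylsilyl triflate, CC(C)(C)[Si](C)(C)OS(=O)(=O)C(F)(F)F
Why: Silyl ether formation at low temperature is selective for the secondary C9 hydroxyl over the hindered tertiary C1 hydroxyl.

Step 13
Reactants: 19 4-(benzyloxy)-3-methoxybenzoic acid
Product: 20 4-(benzyloxy)-3-methoxybenzoyl chloride
Conditions: (COCl)2, DMF (cat.), CH2Cl2, 0 to 25 °C
Reagents that add atoms: oxalyl chloride, O=C(Cl)C(=O)Cl
Why: Acid chloride formation with oxalyl chloride and catalytic DMF; the benzyl ether masks the phenol for the acylation.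

Step 14
Reactants: 18 C9 tert-butyldimethylsilyl ether of diol 17; 20 4-(benzyloxy)-3-methoxybenzoyl chloride
Product: 22 C1 aryl ester C9 silyl ether, via potassium alkoxide 21 (not isolated)
Conditions: KN(SiMe3)2 (1.1 equiv), THF, −78 °C; then 20, −78 to 0 °C
Reagents that add atoms: 4-(benzyloxy)-3-methoxybenzoyl chloride (20), COc1cc(C(Cl)=O)ccc1OCc1ccccc1
Why: O-Acylation of the pre-formed tertiary potassium alkoxide with the aroyl chloride overcomes the low reactivity of the hindered C1 hydroxyl; the C9 oxygen is blocked by the bulky silyl group, which should not migrate at low temperature.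

Step 15
Reactants: 22 C1 aryl ester C9 silyl ether
Product: 23 C1 aryl ester C9 alcohol
Conditions: HF·pyridine, THF, 0 to 25 °C
Reagents that add atoms: none
Why: Fluoride-mediated silyl ether cleavage under acidic rather than basic conditions frees the C9 hydroxyl without 1,3-acyl migration from the tertiary to the secondary oxygen.

Step 16
Reactants: 23 C1 aryl ester C9 alcohol
Product: 24 benzyl-protected 6α,7α-epoxide
Conditions: VO(acac)2 (5 mol %), t-BuOOH (1.5 equiv), CH2Cl2, 0 to 25 °C
Reagents that add atoms: tert-butyl hydroperoxide, CC(C)(C)OO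
Why: Vanadium-catalysed hydroxyl-directed epoxidation of the homoallylic C6=C7 alkene delivers oxygen on the α face, that of the C9 hydroxyl and away from the C4 methyl, and sets C6 and C7.

Step 17
Reactants: 24 benzyl-protected 6α,7α-epoxide
Product: 25 CNP0315707.1
Conditions: H2 (1 atm), Pd/C (10 wt %), EtOAc, 25 °C
Reagents that add atoms: none
Why: Hydrogenolysis of the benzyl aryl ether under neutral conditions frees the phenol; the trisubstituted aliphatic epoxide and the tertiary ester are not benzylic and should survive a short exposure.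

**Compound list**

1 | 2,5-dimethylphenol | Cc1ccc(C)c(O)c1 | starting material
2 | tert-butyl(2,5-dimethylphenoxy)dimethylsilane | Cc1ccc(C)c(O[Si](C)(C)C(C)(C)C)c1 | intermediate
3 | tert-butyl[(2,5-dimethylcyclohexa-1,4-dien-1-yl)oxy]dimethylsilane | CC1=C(O[Si](C)(C)C(C)(C)C)CC(C)=CC1 | intermediate
4 | diallyl carbonate | C=CCOC(=O)OCC=C | starting material
5 | (R)-2-allyl-2,5-dimethylcyclohex-4-en-1-one | C=CC[C@]1(C)CC=C(C)CC1=O | intermediate
6 | 3-[(1R)-1,4-dimethyl-2-oxocyclohex-4-en-1-yl]propanal | O=CCC[C@]1(C)CC=C(C)CC1=O | intermediate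
7 | dimethyl (diazomethyl)phosphonate | COP(=O)(OC)C=[N+]=[N-] | starting material
8 | dimethyl {4-[(1R)-1,4-dimethyl-2-oxocyclohex-4-en-1-yl]-2-oxobutyl}phosphonate | COP(=O)(OC)CC(=O)CC[C@]1(C)CC=C(C)CC1=O | intermediate
9 | (4aR)-4a,7-dimethyl-4,4a,5,8-tetrahydronaphthalen-2(3H)-one (C1 ketone, C9=C10 and C6=C7 alkenes) | C[C@@]12CC=C(C)CC1=CC(=O)CC2 | intermediate
10 | isopropylmagnesium chloride | CC(C)[Mg]Cl | starting material
11 | (2R,4aR)-4a,7-dimethyl-2-(propan-2-yl)-2,3,4,4a,5,8-hexahydronaphthalen-2-ol (C1–OH β, isopropyl α) | CC(C)[C@]1(O)CC[C@]2(C)CC=C(C)CC2=C1 | intermediate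
12 | osmate ester of triol 13 through the C9 and C10 oxygens, TMEDA bound to osmium | O=[Os-2]34(=O)(O[C@]12CC(C)=CC[C@@]1(C)CC[C@](C(C)C)(O)[C@@H]2O3)[N+](C)(C)CC[N+]4(C)C | intermediate
13 | cis-fused triol: 4a,7-dimethyl-2-(propan-2-yl)-1,2,3,4,4a,5,8,8a-octahydronaphthalene-1,2,8a-triol, hydroxyls at C10, C1 and C9 (target numbering) all β, isopropyl α | O[C@]12CC(C)=CC[C@@]1(C)CC[C@](C(C)C)(O)[C@@H]2O | intermediate
14 | C10 methanesulfonate of 13 (C9–OH and C1–OH free) | O[C@]12CC(C)=CC[C@@]1(C)CC[C@](C(C)C)(O)[C@@H]2OS(C)(=O)=O | intermediate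
15 | bis(diethylaluminium) dialkoxide of 14 (C9–O–AlEt2, C1–O–AlEt2) | CC[Al](CC)O[C@]12CC(C)=CC[C@@]1(C)CC[C@](C(C)C)(O[Al](CC)CC)[C@@H]2OS(C)(=O)=O | intermediate
16 | trans-fused hydroxy ketone: 3-hydroxy-6,8a-dimethyl-3-(propan-2-yl)-1,2,3,3a,8,8a-hexahydroazulen-4(5H)-one; C1–OH β, C4–CH3 β, H-10 α, C9 ketone, C6=C7 alkene | O[C@@]1(C(C)C)CC[C@]2(C)CC=C(C)CC(=O)[C@H]21 | intermediate
17 | 1β,9α-diol (9α-alcohol of 16) | O[C@@]1(C(C)C)CC[C@]2(C)CC=C(C)C[C@H](O)[C@H]21 | intermediate
18 | C9 tert-butyldimethylsilyl ether of 17 | O[C@@]1(C(C)C)CC[C@]2(C)CC=C(C)C[C@H](O[Si](C)(C)C(C)(C)C)[C@H]21 | intermediate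
19 | 4-(benzyloxy)-3-methoxybenzoic acid | COc1cc(C(=O)O)ccc1OCc1ccccc1 | starting material
20 | 4-(benzyloxy)-3-methoxybenzoyl chloride | COc1cc(C(Cl)=O)ccc1OCc1ccccc1 | intermediate
21 | potassium C1 alkoxide of 18 | [K+].[O-][C@@]1(C(C)C)CC[C@]2(C)CC=C(C)C[C@H](O[Si](C)(C)C(C)(C)C)[C@H]21 | intermediate
22 | C1 4-(benzyloxy)-3-methoxybenzoate of 18 | COc1cc(C(=O)O[C@@]2(C(C)C)CC[C@]3(C)CC=C(C)C[C@H](O[Si](C)(C)C(C)(C)C)[C@H]32)ccc1OCc1ccccc1 | intermediate
23 | C1 4-(benzyloxy)-3-methoxybenzoate with free 9α-hydroxyl | COc1cc(C(=O)O[C@@]2(C(C)C)CC[C@]3(C)CC=C(C)C[C@H](O)[C@H]32)ccc1OCc1ccccc1 | intermediate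
24 | 6α,7α-epoxide of 23 | COc1cc(C(=O)O[C@@]2(C(C)C)CC[C@]3(C)C[C@@H]4O[C@]4(C)C[C@H](O)[C@H]32)ccc1OCc1ccccc1 | intermediate
25 | CNP0315707.1 | COc1cc(C(=O)O[C@@]2(C(C)C)CC[C@]3(C)C[C@@H]4O[C@]4(C)C[C@H](O)[C@H]32)ccc1O | target

**Count and risks**

Total steps: 17. Longest linear sequence: 16 steps (steps 1 to 12 and 14 to 17, from 2,5-dimethylphenol); step 13 is the one-step side branch.

Steps most likely to fail:

Step 8. The bulky OsO4·TMEDA complex must reach the β face next to the axial C4 methyl. If delivery is slow, undirected osmylation of the C6=C7 alkene or of the α face of C9=C10 takes over, and chemo- and facial selectivity are lost. The fallback sets out from dienol 11 and ties the reagent to the C1 oxygen. Carbonyldiimidazole gives the imidazole carbamate F1, hydroxylamine the N-hydroxy carbamate F2, and pentafluorobenzoyl chloride the N-(pentafluorobenzoyloxy) carbamate F3. Osmium-catalysed tethered aminohydroxylation (K2OsO2(OH)4, t-BuOH/H2O) then closes the oxazolidinone F4 with nitrogen on C10 and hydroxyl on C9; the tether forces both onto the β face and onto the allylic alkene only. Hydrolysis (LiOH, aqueous EtOH, heat) gives the amino diol F5. Diazotisation of its equatorial C10 amine (NaNO2, aqueous AcOH, 0 °C) triggers a Tiffeneau–Demjanov-type loss of N2 with the same shift of C4 from C9 to C10, and the route is rejoined at hydroxy ketone 16.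

Step 10. The C1 alkoxide can also push and the C1–C2 bond is likewise antiperiplanar to the mesylate, so a shift of C2 may compete; a sluggish alkyl shift would also leave time for ethyl transfer from aluminium. The fallback sets out from mesylate 14. The less hindered tertiary hydroxyl at C1 is silylated (TESOTf, 2,6-lutidine, −78 °C; the C9 hydroxyl sits next to quaternary C4) to the C1 triethylsilyl ether mesylate F6, so that only the C9 alkoxide can drive the shift. Et3Al then gives the C1 triethylsilyl ether ketone F7, and HF·pyridine returns to hydroxy ketone 16.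

Step 11. Exchange of the hindered tertiary hydroxyl onto boron may be too slow, so that external hydride attack from the more open H-10 side gives the 9β epimer (poor facial selectivity). The fallback sets out from hydroxy ketone 16 and makes that epimer on purpose: NaBH4 in MeOH gives the 9β-hydroxy diol F8. Mitsunobu inversion (4-nitrobenzoic acid, PPh3, DIAD) gives the 9α 4-nitrobenzoate F9, and methanolysis (K2CO3, MeOH) returns to diol 17.

**Further compounds**

F1 | step 8 | C1 imidazole-1-carboxylate of dienol 11 | CC(C)[C@]1(OC(=O)n3ccnc3)CC[C@]2(C)CC=C(C)CC2=C1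
F2 | step 8 | C1 N-hydroxy carbamate of dienol 11 | CC(C)[C@]1(OC(=O)NO)CC[C@]2(C)CC=C(C)CC2=C1
F3 | step 8 | C1 N-(pentafluorobenzoyloxy) carbamate of dienol 11 | CC(C)[C@]1(OC(=O)NOC(=O)c3c(F)c(F)c(F)c(F)c3F)CC[C@]2(C)CC=C(C)CC2=C1
F4 | step 8 | cis-fused oxazolidinone bridging C1–O and C10–N, with C9β-OH | O[C@]12CC(C)=CC[C@@]1(C)CC[C@]3(C(C)C)OC(=O)N[C@H]23
F5 | step 8 | 10β-amino-1β,9β-diol (cis-fused) | O[C@]12CC(C)=CC[C@@]1(C)CC[C@](C(C)C)(O)[C@@H]2N
F6 | step 10 | C1 triethylsilyl ether of mesylate 14 | O[C@]12CC(C)=CC[C@@]1(C)CC[C@](C(C)C)(O[Si](CC)(CC)CC)[C@@H]2OS(C)(=O)=O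
F7 | step 10 | C1 triethylsilyl ether of hydroxy ketone 16 | CC[Si](CC)(CC)O[C@@]1(C(C)C)CC[C@]2(C)CC=C(C)CC(=O)[C@H]21
F8 | step 11 | 1β,9β-diol (C9 epimer of 17) | O[C@@]1(C(C)C)CC[C@]2(C)CC=C(C)C[C@@H](O)[C@H]21
F9 | step 11 | 9α 4-nitrobenzoate of diol 17 | O[C@@]1(C(C)C)CC[C@]2(C)CC=C(C)C[C@H](OC(=O)c3ccc(cc3)[N+](=O)[O-])[C@H]21
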